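The product to watch is monomer in chains, and the chain length is that amount divided by the living ends that share it.

common to all: initiator 25 µM; time 5.0 min

| run | free monomer | remark |
|---|---|---|
| north-east | 5.0 mM (fed, over 2.0 s) | the fed solution adds 0.20 times the starting volume |
| north-west | 8.0 mM (fed, over 2.0 s) | the fed solution adds 0.20 times the starting volume |

    free monomer + initiator → living end + monomer in chains (k1 = 30.0 M⁻¹ s⁻¹)
    free monomer + living end → monomer in chains + living end, rate k2*[living end]*[free monomer] (k2 = 524 M⁻¹ s⁻¹)
    initiator → spent initiator (k3 = 0.0448 s⁻¹)
    free monomer → uncatalysed product (k4 = 0.0135 s⁻¹)

- which of the two ends with the longer chains by the average number of monomer units in a chain (chains begun, living or dead) ("neither" if they lie within 10 %) (north-east / north-west / neither)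
- average number of monomer units in a chain (chains begun, living or dead) at the end, north-east
- average number of monomer units in a chain (chains begun, living or dead) at the end, north-west

- amounts are per litre of the starting volume; all of the dose is in the solution fed
- the average divides the monomer in chains by the number of chains begun, living and dead together
- run time (north-east): 5.0 min

We reckon north-east in concentrations of the final volume, where the charge of free monomer comes to m = 4.17 mM and that of initiator to n = 20.8 µM. The curve of monomer in chains starts flat: at the start neither free monomer nor living end stands in the flask. With free monomer held at m, initiator goes to living ends at 0.125 s⁻¹ and to spent initiator at 0.0448 s⁻¹, so we reckon that a share of 73.6 % begins chains. We put the knee at about 5.89 s, later than the end of the feed at 2.0 s, and beyond it we take the living ends to level off at L = 15.3 µM.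

Beyond the knee in north-east, we have free monomer decay by two pseudo-first-order exits: propagation at 0.00804 s⁻¹ and uncatalysed loss at 0.0135 s⁻¹, which is faster. The carried quantity is B = 25.8 µM, the living-end concentration at which propagation and uncatalysed loss take free monomer equally fast. In our reckoning for north-east, monomer in chains bends over with a half-life of 32.2 s and runs into a level of L/(L+B) = 37.3 % of the charge. At that rate we reckon free monomer in north-east at 0.156 % of its charge by 5.0 min. The length is then m/(L+B) = 101 in north-east. In north-west, a diluted charge of 6.67 mM gives L = 17.0 µM and a length of 156, which is 53.7 % longer and past the 10 % margin.

The forecast names north-west with 96 and 151, a little below our lengths, and says “this outweighs its slightly larger number of chains”. The simulation gives north-west, with 97.0 in north-east and 151 in north-west, so our north-east length runs 4.57 % high.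

North-east ends with 0.0143 mM of living ends, below B, and holds 66.6 % of the free monomer charged as uncatalysed product against 33.2 % in chains. Taking the uncatalysed step away lifts the north-east length from 97.0 to 255. A flask like north-east but charged with 0.10 mM of initiator ends with 0.0552 mM of living ends, above B, so m/(L+B) gives 51.5 against its simulated 48.3, and monomer in chains holds 64.0 % of the free monomer charged.

The constants were set for the occasion, and the outcome is calculated.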